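## Analysis of the target

- The target 17 is a 20-membered macrocycle in which two benzene rings are joined twice: by a diaryl ether oxygen and by an unbranched chain of twelve methylene groups.
- Ring A is the monohydroxy ring, a 1,3,5-trisubstituted benzene carrying the hydroxyl, the ether oxygen and chain end C12. Ring B is the dihydroxy ring: its two hydroxyls flank the ether oxygen and the carbon para to that oxygen carries chain end C1 (the chain is numbered C1 to C12 from ring B to ring A).
- The large ring contains four atoms of ring B, three atoms of ring A, the oxygen and the twelve chain carbons.
- There is no stereocenter, and with so long a tether no stable planar chirality is expected, so the synthesis has no stereochemical task.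
- The sensitive part is the set of three free phenols, above all the electron-rich ring B (a pyrogallol 2-aryl ether), which is easily oxidised in base and air. The phenols are therefore carried as methyl ethers to the last step.
- The difficulties are the crowded ether oxygen on ring B, which sits between two oxygen substituents and faces a ring A with no activating group, and a chain that offers no functional group to show where the macrocycle should be closed.
- The strategy rests on that lack of functionality. Any chain carbon can be brought in as a one-carbon linchpin whose function is erased afterwards. Ring B with C1 to C3 and both flanking oxygens in place can be bought as 4-allyl-2,6-dimethoxyphenol 1, so the linchpin is set at C4 and C5 to C12 become an eight-carbon arm on ring A.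

## Retrosynthetic reasoning

**17 ⇒ 16.** The three phenolic O–H bonds are replaced by O–CH3 bonds. Methyl ethers are already present in 1 and 2, survive every base, borane, palladium and hydride step, and come off together at the end. The forward step must cleave three aryl methyl ethers without touching the diaryl ether, which is possible because an aryl–O–aryl unit has no carbon open to SN2 attack.

**16 ⇒ 14.** C4 of the saturated chain is given a carbonyl group. This adds nothing to the skeleton but marks the carbon through which the ring is closed. The forward step is a ketone-to-methylene reduction on an unactivated dialkyl ketone in the presence of aryl ethers.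

**14 ⇒ 9 + 10.** The bonds C3–C4 and C4–C5 are cut, and C4 becomes the doubly nucleophilic carbon of TosMIC 10, a masked carbonyl dianion; the partners are the two primary bromides of 9. The cut is made here for three reasons:
- C1 to C3 coincide with the allyl group of 1.
- Both electrophilic carbons are unbranched and far from the crowded ether.
- Two C–C bonds and the ring are formed in one operation from a reagent that brings exactly one carbon.

A cut nearer to either ring would bring a benzylic or homobenzylic halide into play and would require a longer arm on the other ring. The forward reaction must achieve two SN2 alkylations, the second intramolecular, and then unmask the ketone.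

**9 ⇒ 8.** The two C–Br bonds are traced back to C–OH bonds. Both ends can then be made by reliable oxygen-delivering chemistry and activated in a single step. The forward reaction must convert two primary alcohols into bromides under neutral conditions.

**8 ⇒ 5 + 6.** The bond between ring A and C12 is cut. Ring A becomes the aryl bromide 5, and C5 to C12 come from the terminal alkene 6 through its anti-Markovnikov alkylborane 7. An sp2–sp3 cross-coupling places the arm exactly at the carbon that carried bromine in 2, which no electrophilic alkylation of ring A could do. The forward step must couple a primary alkylborane without β-hydride elimination and in the presence of free hydroxyl groups.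

**5 ⇒ 3.** The hydroxyl at C3 is traced back to the terminal alkene of the allyl group through alkylborane 4. This step is placed before the cross-coupling so that 5 has no alkene that could take up borane during the formation of 7. The forward step needs anti-Markovnikov regiochemistry and must leave the aryl bromide alone.

**3 ⇒ 1 + 2.** The ring A carbon–oxygen bond of the diaryl ether is cut. Ring A has no electron-withdrawing group, so SNAr is excluded, and the phenol 1 is flanked by two methoxy groups. An oxidative copper-mediated coupling of the phenol with the arylboronic acid 2 is therefore chosen: it runs at room temperature, accepts ortho-substituted phenols, and keeps the bromine of 2 as the handle for the next C–C bond. All four starting materials (1, 2, 6 and 10) are commercial.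

## Alternatives that were turned down

**Alternative 1:** Ring B itself is taken apart.
- Disconnection: four ring carbons and an ester come from an aryloxy-acetoacetate unit attached to the ring A oxygen, and two come from an ynoate at the end of a twelve-methylene arm, as in the open-chain precursor A2.
- Forward key step: base would make the central carbon of the keto ester add to the β-carbon of the ynoate, closing the 20-membered ring. The aryloxy-bearing carbon would then condense with the ynoate ester to close ring B, giving the macrocyclic methyl β-resorcylate A1.
- For: the crowded diaryl ether is never made by an aryl coupling, since the oxygen is alkylated while ring B does not yet exist, and one step builds an arene and the macrocycle. On these two points it is stronger than the chosen route.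
- Against:
  - The ring-closing event is a Michael addition onto a β-alkyl ynoate, a modest acceptor. At the dilution a 20-membered ring demands, this bimolecular-type step is slow, while the keto ester can add to a second molecule.
  - After the Michael step the enolate oxygen can attack the ester and give a 2-pyranone instead of the carbocycle.
  - The ester in A1 is not in the target and costs a saponification and a decarboxylation.
  - A2 needs a 15-carbon ynoate arm built on ring A over several steps.
- Comparison: the chosen route buys ring B complete with three chain carbons, closes the ring by plain SN2 at primary carbons, and removes its one auxiliary function (the C4 ketone) in one step.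

**Alternative 2:** Ring A is taken apart.
- Disconnection: the open-chain precursor A4 carries an ethynyl ether on the ring B oxygen and, at the end of the twelve-methylene arm, an α-methylene diazoketone.
- Forward key step: irradiation would trigger a photochemical Wolff rearrangement to a vinylketene. This adds to the ynol ether, and the cyclobutenone opens and recloses by electrocyclisation to give the ring A phenol and the macrocycle at once, as A3.
- For: ring A arrives with its 1,3,5 pattern fixed by mechanism and with a free hydroxyl, and only one demethylation separates A3 from 17. The endgame is one step shorter than that of the chosen route.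
- Against:
  - The first bond-forming event is a [2+2] addition between two chain ends across a 20-membered ring. A vinylketene does not live long enough to wait for that encounter, so dimerisation and capture by traces of nucleophile should win at high dilution.
  - The ethynyl ether of a 2,6-dimethoxyphenol is a fragile group that has to be carried through the construction of the arm.
  - The 2-substituted acryloyl diazomethane unit can cyclise onto its own alkene or polymerise.
  - The linear sequence to A4 is long.
- Comparison: the chosen route gives up the short endgame but closes the ring through a long-lived, stabilised carbanion and ordinary alkyl bromides, for which dilution works as intended.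

**Alternative 3:** The chain is cut at C11–C12 and a sulfur atom is inserted.
- Disconnection: the 21-membered benzylic sulfone A6.
- Forward key step: one-pot α-halogenation under basic conditions, closure to the episulfone and loss of SO2 (Ramberg–Bäcklund reaction) would contract the ring and form the C11=C12 alkene, giving the macrocyclic styrene A5.
- For: sulfur-based ring closure by a soft thiolate is among the most dependable macrocyclisations, and the ring contraction is well suited to benzylic sulfones. On the reliability of ring closure this alternative is at least as strong as the chosen route. Either α-position of A6 leads to the same alkene, so regiochemistry of halogenation does not matter.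
- Against:
  - Ring A must be prepared with a benzylic leaving group, and ring B needs an eleven-carbon arm, so the three carbons of the allyl group must be extended by eight.
  - After the ring is closed there are still four steps: S-oxidation, ring contraction, hydrogenation of an E/Z alkene mixture and demethylation.
- Comparison: the chosen route needs two steps after ring closure, takes the linchpin and both arms from commercial pieces, and makes two C–C bonds in the ring-closing operation, with no alkene geometry to manage.

Key step: step 5

Remark: 17 is achiral. Intermediates 11, 12 and 13 each carry one stereogenic carbon, arise as racemates and lose it within step 5, and hydrazone 15 arises as an E/Z mixture, so all are drawn without configuration.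

## Route

Step 1
Reactants: 1 4-allyl-2,6-dimethoxyphenol; 2 (3-bromo-5-methoxyphenyl)boronic acid
Product: 3 2-(3-bromo-5-methoxyphenoxy)-1,3-dimethoxy-5-(prop-2-en-1-yl)benzene
Conditions: 2 (2 equiv), Cu(OAc)2 (1 equiv), pyridine (5 equiv), 4 Å MS, CH2Cl2, dry air, rt
Reagents that add atoms: none
Why: Chan–Lam oxidative C–O coupling: the aryl group of 2 is transferred to divalent copper, the phenoxide of 1 binds, and after oxidation to trivalent copper the C–O bond forms by reductive elimination at room temperature, with air returning the copper to the divalent state. Phenols with two ortho substituents are accepted in this coupling, and the aryl bromide and the allyl group are not touched.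

Step 2
Reactants: 3 2-(3-bromo-5-methoxyphenoxy)-1,3-dimethoxy-5-(prop-2-en-1-yl)benzene
Product: 5 3-[4-(3-bromo-5-methoxyphenoxy)-3,5-dimethoxyphenyl]propan-1-ol, via B-alkyl-9-BBN adduct 4 (not isolated)
Conditions: 9-BBN (1.5 equiv), THF, 0 °C to rt; then 3 M aq. NaOH, 30% H2O2, 0 °C to rt
Reagents that add atoms: hydrogen peroxide, OO (the hydroxyl oxygen of 5); 9-borabicyclo[3.3.1]nonane, B1C2CCCC1CCC2 (the boron and bicyclic residue of 4 only, none remains in 5)
Why: Brown hydroboration–oxidation: the bulky dialkylborane places boron on the terminal carbon of the allyl group with high anti-Markovnikov selectivity, and alkaline peroxide replaces boron by hydroxyl; the aryl bromide is inert. Doing this before the cross-coupling removes the only alkene of the diaryl ether, so no borane can add to it in step 3.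

Step 3
Reactants: 5 3-[4-(3-bromo-5-methoxyphenoxy)-3,5-dimethoxyphenyl]propan-1-ol; 6 oct-7-en-1-ol
Product: 8 8-{3-[4-(3-hydroxypropyl)-2,6-dimethoxyphenoxy]-5-methoxyphenyl}octan-1-ol, via octylborane 7 (not isolated)
Conditions: 6 (1.5 equiv), 9-BBN (3.1 equiv), THF, 0 °C to rt; then 5, PdCl2(dppf) (5 mol %), 3 M aq. NaOH, 65 °C
Reagents that add atoms: 9-borabicyclo[3.3.1]nonane, B1C2CCCC1CCC2 (the two boron residues of 7 only, none remains in 8)
Why: B-alkyl Suzuki–Miyaura coupling: 9-BBN adds to the terminal alkene of 6 and a second equivalent is taken up by its hydroxyl group as a borinate; hydroxide turns the borane into a borate that hands its primary alkyl group to the arylpalladium bromide formed from 5 and zerovalent palladium. The wide bite angle of dppf favours reductive elimination over β-hydride elimination, and the free hydroxyl groups are compatible with the aqueous base, so no protecting group is needed.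

Step 4
Reactants: 8 8-{3-[4-(3-hydroxypropyl)-2,6-dimethoxyphenoxy]-5-methoxyphenyl}octan-1-ol
Product: 9 2-[3-(8-bromooctyl)-5-methoxyphenoxy]-5-(3-bromopropyl)-1,3-dimethoxybenzene
Conditions: CBr4 (2.6 equiv), PPh3 (2.6 equiv), CH2Cl2, 0 °C to rt
Reagents that add atoms: carbon tetrabromide, BrC(Br)(Br)Br
Why: Appel reaction: PPh3 and CBr4 give a bromophosphonium salt, each primary alcohol is converted into an alkoxyphosphonium ion, and bromide displaces Ph3P=O by SN2. The neutral conditions leave the electron-rich arenes and the ethers alone, and both hydroxyl groups are primary and unhindered.

Step 5
Reactants: 9 2-[3-(8-bromooctyl)-5-methoxyphenoxy]-5-(3-bromopropyl)-1,3-dimethoxybenzene; 10 p-toluenesulfonylmethyl isocyanide (TosMIC)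
Product: 14 macrocyclic C4 ketone trimethyl ether, via propyl-arm monoalkylate 11 (not isolated), via octyl-arm monoalkylate 12 (not isolated), via macrocyclic tosyl isocyanide 13 (not isolated)
Conditions: NaH (4 equiv), n-Bu4NI (0.2 equiv), DMSO/Et2O (1:3), rt, 9 and 10 (1.05 equiv) added together by syringe pump over 12 h to a final 3 mM; aqueous work-up; then conc. aq. HCl, CH2Cl2, rt
Reagents that add atoms: water, O (the carbonyl oxygen of 14)
Why: TosMIC 10 serves as a carbonyl dianion equivalent (van Leusen dialkylation): its methylene, flanked by sulfonyl and isocyanide groups, is deprotonated by NaH, and the carbanion displaces one primary bromide of 9 by SN2 to give 11 or 12, depending on which arm reacts first. The remaining C–H is still acidic enough for NaH, and the second carbanion closes the 20-membered ring by an intramolecular exo-tet SN2 displacement of the other primary bromide (20-exo-tet), giving 13. The closest known reaction type is the dialkylation of TosMIC with α,ω-dihalides to carbocyclic and cyclophane ketones. Both orders of alkylation lead to the same ring, so no selectivity between the two bromides is required. The selectivity that matters is ring closure against chain growth; slow joint addition keeps the stationary concentration of open-chain bromo carbanions low, and both electrophilic carbons are unbranched and remote from the crowded diaryl ether, so the twelve-carbon loop can fold without strain. Catalytic n-Bu4NI converts the bromides into more reactive iodides in the flask. Brief treatment of crude 13 with aqueous HCl hydrates the isocyanide to an N-formyl amine, p-toluenesulfinate leaves, and the N-formyl imine hydrolyses to ketone 14, conditions to which the aryl methyl ethers and the diaryl ether are inert. The substituted carbon of 13 is stereogenic but is formed as a racemate and becomes the trigonal carbonyl carbon, so no stereocenter has to be controlled.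

Step 6
Reactants: 14 macrocyclic C4 ketone trimethyl ether
Product: 16 macrocyclic trimethyl ether with a saturated C1–C12 chain, via hydrazone 15 (not isolated)
Conditions: N2H4·H2O (10 equiv), KOH (10 equiv), diethylene glycol, 130 °C; then distil off H2O and excess N2H4, 200 °C
Reagents that add atoms: hydrazine, NN (the two nitrogen atoms of 15 only, none remains in 16)
Why: Wolff–Kishner reduction in the Huang-Minlon procedure: hydrazone 15 forms, base shifts a proton from nitrogen to carbon, and loss of N2 leaves a methylene group at C4. The diaryl ether is stable to hot KOH, and any partial O-demethylation is harmless because step 7 removes all methyl ethers, so such a mixture would be carried on unseparated.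

Step 7
Reactants: 16 macrocyclic trimethyl ether with a saturated C1–C12 chain
Product: 17 target macrocyclic triphenol
Conditions: BBr3 (6 equiv), CH2Cl2, −78 °C to rt; then H2O, 0 °C, under argon
Reagents that add atoms: none
Why: Lewis acid cleavage of aryl methyl ethers: BBr3 binds each methoxy oxygen, bromide attacks the methyl carbon by SN2, and hydrolysis of the aryl borates frees the three phenols. The diaryl ether survives because neither of its carbons can undergo SN2, and the work-up is kept under inert gas because the triphenol is oxidisable.

## Compound list

1 | 4-allyl-2,6-dimethoxyphenol | COc1cc(CC=C)cc(OC)c1O | starting material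
2 | (3-bromo-5-methoxyphenyl)boronic acid | COc1cc(Br)cc(c1)B(O)O | starting material
3 | 2-(3-bromo-5-methoxyphenoxy)-1,3-dimethoxy-5-(prop-2-en-1-yl)benzene | COc1cc(Br)cc(c1)Oc1c(OC)cc(CC=C)cc1OC | intermediate
4 | 9-{3-[4-(3-bromo-5-methoxyphenoxy)-3,5-dimethoxyphenyl]propyl}-9-borabicyclo[3.3.1]nonane (not isolated) | COc1cc(Br)cc(c1)Oc1c(OC)cc(CCCB2C3CCCC2CCC3)cc1OC | intermediate
5 | 3-[4-(3-bromo-5-methoxyphenoxy)-3,5-dimethoxyphenyl]propan-1-ol | COc1cc(Br)cc(c1)Oc1c(OC)cc(CCCO)cc1OC | intermediate
6 | oct-7-en-1-ol | OCCCCCCC=C | starting material
7 | 9-{8-[(9-borabicyclo[3.3.1]nonan-9-yl)oxy]octyl}-9-borabicyclo[3.3.1]nonane (not isolated) | C1CCC2CCCC1B2OCCCCCCCCB1C2CCCC1CCC2 | intermediate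
8 | 8-{3-[4-(3-hydroxypropyl)-2,6-dimethoxyphenoxy]-5-methoxyphenyl}octan-1-ol | COc1cc(CCCCCCCCO)cc(c1)Oc1c(OC)cc(CCCO)cc1OC | intermediate
9 | 2-[3-(8-bromooctyl)-5-methoxyphenoxy]-5-(3-bromopropyl)-1,3-dimethoxybenzene | COc1cc(CCCCCCCCBr)cc(c1)Oc1c(OC)cc(CCCBr)cc1OC | intermediate
10 | p-toluenesulfonylmethyl isocyanide (TosMIC) | Cc1ccc(cc1)S(=O)(=O)C[N+]#[C-] | starting material
11 | 2-[3-(8-bromooctyl)-5-methoxyphenoxy]-5-[4-isocyano-4-(4-methylbenzenesulfonyl)butyl]-1,3-dimethoxybenzene (racemic, not isolated) | COc1cc(CCCCCCCCBr)cc(c1)Oc1c(OC)cc(CCCC([N+]#[C-])S(=O)(=O)c2ccc(C)cc2)cc1OC | intermediate
12 | 5-(3-bromopropyl)-2-{3-[9-isocyano-9-(4-methylbenzenesulfonyl)nonyl]-5-methoxyphenoxy}-1,3-dimethoxybenzene (racemic, not isolated) | COc1cc(CCCCCCCCC([N+]#[C-])S(=O)(=O)c2ccc(C)cc2)cc(c1)Oc1c(OC)cc(CCCBr)cc1OC | intermediate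
13 | macrocyclic tosyl isocyanide: the 20-membered ring of 14 in which C4 carries an isocyano and a 4-methylbenzenesulfonyl group in place of the oxo group (racemic, not isolated) | COc1cc2cc(c1)Oc1c(OC)cc(cc1OC)CCCC([N+]#[C-])(S(=O)(=O)c3ccc(C)cc3)CCCCCCCC2 | intermediate
14 | macrocyclic C4 ketone trimethyl ether: ring A (5-methoxy-1,3-phenylene) and ring B (2,6-dimethoxy-1,4-phenylene, ether oxygen between the two methoxy groups) joined by the ether oxygen and by the chain ring B–(CH2)3–C(=O)–(CH2)8–ring A | COc1cc2cc(c1)Oc1c(OC)cc(cc1OC)CCCC(=O)CCCCCCCC2 | intermediate
15 | hydrazone of 14 at C4 (E/Z mixture, not isolated) | COc1cc2cc(c1)Oc1c(OC)cc(cc1OC)CCCC(=NN)CCCCCCCC2 | intermediate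
16 | macrocyclic trimethyl ether: as 14 but with C4 as a methylene group, so that the chain is (CH2)12 | COc1cc2cc(c1)Oc1c(OC)cc(cc1OC)CCCCCCCCCCCC2 | intermediate
17 | target macrocyclic triphenol: ring A with one hydroxyl, ring B with two hydroxyls flanking the ether oxygen, (CH2)12 chain from the para carbon of ring B to the meta carbon of ring A | Oc1cc2cc(c1)Oc1c(O)cc(cc1O)CCCCCCCCCCCC2 | target

## Step count and least certain steps

Total step count: 7 steps. Longest linear sequence: 7 steps (1 to 17); 2, 6 and 10 enter as purchased reagents.

**Step 5 (key step).**
- Most likely failure: chain growth instead of ring closure. The first alkylation is bimolecular and is slowed by the dilution that the second, ring-closing alkylation needs, so open-chain bromo carbanions may meet a second dibromide and oligomerise. Self-condensation of the TosMIC anion may also compete.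
- Fallback: leave the linchpin idea and close the ring by alkene metathesis at C2–C3. It sets out from 3 and returns at 16.
  - Negishi coupling of the aryl bromide of 3 with undec-10-en-1-ylzinc bromide F1 (from 11-bromoundec-1-ene, Zn dust and LiCl in THF; PdCl2(dppf), THF, 50 °C) should give the diene 2-[3-methoxy-5-(undec-10-en-1-yl)phenoxy]-1,3-dimethoxy-5-(prop-2-en-1-yl)benzene F2.
  - Ring-closing metathesis with the second-generation Grubbs catalyst in CH2Cl2 at about 2 mM and 40 °C should give the 20-membered C2=C3 macrocyclic alkene F3 as an E/Z mixture.
  - Hydrogenation (H2, Pd/C, EtOAc) should then give 16.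

**Step 1.**
- Most likely failure: slow C–O bond formation at the crowded phenol oxygen. Oxidative degradation of the electron-rich phenol by divalent copper and air, and protodeboronation or homocoupling of the boronic acid, could then take over.
- Fallback: reverse the polarity of the ring A partner. It sets out from 1 and returns at 3. Ullmann-type coupling of 1 with an excess of 1,3-dibromo-5-methoxybenzene (COc1cc(Br)cc(Br)c1; CuI, picolinic acid, K3PO4, DMSO, 90 °C) should give 3 directly under monovalent copper catalysis without an oxidant. The dibromide is symmetric, so mono-coupling gives a single product, and no new compound is passed (F0).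

**Step 3.**
- Most likely failure: uptake of borane by the hydroxyl group of 6 leaves the hydroboration incomplete, and residual B–H then reduces the arylpalladium intermediate (hydrodebromination). β-Hydride elimination from the alkylpalladium species is a second possibility.
- Fallback: replace the sp2–sp3 coupling by an sp2–sp coupling. It sets out from 5 and returns at 8. Sonogashira coupling of 5 with oct-7-yn-1-ol (PdCl2(PPh3)2, CuI, Et3N, 70 °C) should give the aryl alkyne 8-{3-[4-(3-hydroxypropyl)-2,6-dimethoxyphenoxy]-5-methoxyphenyl}oct-7-yn-1-ol F4, and hydrogenation (H2, Pd/C, EtOAc) should give 8.

**Step 6.**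
- Most likely failure: incomplete reduction through azine formation between hydrazone and unreacted ketone in the hot medium, together with partial loss of methyl groups that makes the product mixture hard to purify before step 7.
- Fallback: remove the carbonyl group through sulfur. It sets out from 14 and returns at 16. Ethane-1,2-dithiol and BF3·OEt2 in CH2Cl2 should give the spiro 1,3-dithiolane at C4 of the macrocycle F5, and Raney Ni in refluxing EtOH should desulfurise it to 16 (Mozingo reduction) under neutral conditions.

## Further compounds

F1 | step 5 | undec-10-en-1-ylzinc bromide | Br[Zn]CCCCCCCCCC=C
F2 | step 5 | 2-[3-methoxy-5-(undec-10-en-1-yl)phenoxy]-1,3-dimethoxy-5-(prop-2-en-1-yl)benzene | COc1cc(CCCCCCCCCC=C)cc(c1)Oc1c(OC)cc(CC=C)cc1OC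
F3 | step 5 | 20-membered C2=C3 macrocyclic alkene trimethyl ether (E/Z mixture) | COc1cc2cc(c1)Oc1c(OC)cc(cc1OC)CC=CCCCCCCCCC2
F0 | step 1 | none | none
F4 | step 3 | 8-{3-[4-(3-hydroxypropyl)-2,6-dimethoxyphenoxy]-5-methoxyphenyl}oct-7-yn-1-ol | COc1cc(C#CCCCCCCO)cc(c1)Oc1c(OC)cc(CCCO)cc1OC
F5 | step 6 | spiro 1,3-dithiolane at C4 of the macrocyclic trimethyl ether | COc1cc2cc(c1)Oc1c(OC)cc(cc1OC)CCCC1(SCCS1)CCCCCCCC2
A1 | alternative 1 | macrocyclic methyl β-resorcylate (ring B carrying a methyl ester next to the chain) | COc1cc2cc(c1)Oc1c(O)c(C(=O)OC)c(cc1O)CCCCCCCCCCCC2
A2 | alternative 1 | methyl 15-[3-methoxy-5-(4-methoxy-2,4-dioxobutoxy)phenyl]pentadec-2-ynoate | COC(=O)C#CCCCCCCCCCCCCc1cc(OC)cc(OCC(=O)CC(=O)OC)c1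
A3 | alternative 2 | macrocyclic ring A phenol with ring B as its dimethyl ether | Oc1cc2cc(c1)Oc1c(OC)cc(cc1OC)CCCCCCCCCCCC2
A4 | alternative 2 | 1-diazo-15-[4-(ethynyloxy)-3,5-dimethoxyphenyl]-3-methylidenepentadecan-2-one | COc1cc(CCCCCCCCCCCCC(=C)C(=O)C=[N+]=[N-])cc(OC)c1OC#C
A5 | alternative 3 | macrocyclic (E)-C11=C12 alkene trimethyl ether | C1CCCCCCCCc2cc(OC)c(c(OC)c2)Oc2cc(OC)cc(c2)/C=C/C1
A6 | alternative 3 | 21-membered benzylic sulfone trimethyl ether (SO2 between C11 and C12) | COc1cc2cc(c1)Oc1c(OC)cc(cc1OC)CCCCCCCCCCCS(=O)(=O)C2
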